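The pitfall is to count reagent as charged. At 0.300 M, double product has a half-life of 3.57 h by step 4, so 20 h looks like 5.60 half-lives.

substrate 0.20 M; reagent 0.300 M; time 20 h

    substrate + reagent → mono adduct (k1 = 0.00558 M⁻¹ min⁻¹)
    substrate + mono adduct → side product (k2 = 0.0270 M⁻¹ min⁻¹)
    reagent + mono adduct → double product (k3 = 0.0168 M⁻¹ min⁻¹)
    reagent + double product → triple product (k4 = 0.0108 M⁻¹ min⁻¹)
    triple product → over-reaction product (k5 = 2.77 × 10⁻⁶ min⁻¹)
    reagent ⇌ dormant form (K6 = 1.02, k6 = 0.00269 min⁻¹)

- percentages count the substrate that a species holds: one side product counts as two
- the reaction counts as stopped when no species that holds the substrate changes by six tenths of a point or more over the second half of the time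
- run time (flask): 20 h

- the state of affairs at 20 h: stopped, and by what, or still going (all of the substrate has reacted / the reagent has run out first / it is still moving / forward and back rates have come level)
- triple product at 20 h, in percent of the substrate charged

My reckoning, step by step:

1. Find the free reagent. At equilibrium the dormant form takes about half of it, which leaves a pool of 0.149 M. The exchange relaxes with a time constant of about 3.13 h, less than the run.

2. Split the mono adduct. Take substrate at half its charge. Step 3 then gets a share of 0.480 and step 2 gets the rest.

3. Count turnovers, treating each reagent step as pseudo-first-order: rate constant times free reagent times time. Step 1 gets 0.994. Each passage costs 1.52 substrate, so 22.1 % remains and 24.6 % of the charge passes step 3.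

4. Step 4 gets 1.92. Suppose double product forms evenly over the run. The share gone on is then one minus (one minus exp(−count))/count, here 0.556. That gives triple product of 13.7 %.

5. Now the weak link: the pool was held constant. This route uses 0.179 M of reagent, so free reagent ends near 0.0598 M. Its mean is 0.104 M.

6. Repeat with that mean. The share is 0.393, substrate left is 32.6 %, and 16.5 % passes step 3. The turnover count of step 4, its rate constant times mean free reagent times time, is 1.35. The share gone on is 0.451. I commit to triple product of 7.44 %, still moving.

The forecast says it is still moving, with triple product at 10 %, from “a rough mental march through the two sequential reagent additions”. Its figure is higher than mine.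

The simulation gives it is still moving, with triple product at 8.21 %.

In this flask the turnover count of 1.35 is smaller than the 3.89 that the charged reagent suggests, and it gives a share gone on of 0.451, while triple product 8.21 % beside double product 8.38 % reads 0.495. In the neighbour flask with 0.51 M of reagent, a mean of its pool and its final free reagent, 24.7 % of its charge, gives 0.189 M, a count of 2.45 and a share of 0.627, while its triple product 23.4 % beside double product 10.9 % reads 0.682.

(The numbers come from no measurement, and the outcome is calculated.)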